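The time of reading is what separates the three flasks asked about. Dawn, spring and noon share a recipe, with Z at 0.20 M, and stop at 50 min, 150 min and 450 min.

| setting | Saturday's | Sunday's | dawn | noon | spring |
|---|---|---|---|---|---|
| Z | 0.10 M | 0.15 M | 0.20 M | 0.20 M | 0.20 M |
| E | 1 equiv | 1 equiv | 1.00 equiv | 1.00 equiv | 1.00 equiv |
| D | 0.5 mol% | 0.5 mol% | 0.5 mol% | 0.5 mol% | 0.5 mol% |
| remark | run made earlier | run made earlier |  |  |  |
| time |  |  | 50 min | 450 min | 150 min |

| run | time / min | Z / % | Q / % | J / % |
|---|---|---|---|---|
| Saturday's | 3.00 | 96 | 0 | 0 |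
| Saturday's | 10.0 | 92 | 2 | 0 |
| Saturday's | 15.0 | 92 | 8 | 1 |
| Saturday's | 25.0 | 86 | 11 | 4 |
| Saturday's | 40.0 | 80 | 17 | 0 |
| Saturday's | 50.0 | 76 | 21 | 0 |
| Saturday's | 60.0 | 70 | 28 | 1 |
| Sunday's | 5.00 | 98 | 4 | 3 |
| Sunday's | 8.00 | 93 | 5 | 0 |
| Sunday's | 12.0 | 92 | 6 | 0 |
| Sunday's | 15.0 | 91 | 8 | 0 |
| Sunday's | 25.0 | 84 | 18 | 2 |
| Sunday's | 40.0 | 80 | 22 | 0 |
| Sunday's | 60.0 | 66 | 34 | 0 |

(each reading ± 2 percentage points)

* which of these there is most of at the end, counted by the Z in it, dawn (Z / J / Q)
* which of these there is most of at the end, counted by the Z in it, noon (Z / J / Q)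
* which of these there is most of at the end, counted by the Z in it, spring (Z / J / Q)
* how much there is at the end of the one of these that leads, in percent of the Z charged: dawn
* how much there is at the end of the one of these that leads, in percent of the Z charged: noon
* how much there is at the end of the one of these that leads, in percent of the Z charged: spring

- the analysis behind the earlier runs scatters by 2 percentage points, standard deviation

A quick number needs a scale, and its zero is the first-order case, in which percent curves from different charges coincide and one constant serves any [Z]. Each run's last reading gives such a constant, the logarithm of charged over remaining Z divided by the time: 0.00594 min⁻¹ for Saturday's run at 0.10 M and 0.00693 min⁻¹ for Sunday's at 0.15 M. Sunday's constant is larger, so the runs sit a little off the zero, and the exponent s of [Z] in the constant reads 0.377. But the two readings of Z behind it differ by 4 percentage points against a scatter of 2 points, so s is a loose reading.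

Carried to 0.20 M, this gives the percent clock, the flask's pseudo-first-order constant, 0.00772 min⁻¹. The reckoning here therefore puts Z in the lead at dawn with 68.0 %, and Q in the lead at spring with 68.6 % and at noon with 96.9 %.

The forecast sent with the question names the same leaders, Z, Q and Q, but gives other amounts: 71 % at dawn, 75 % at spring and 88 % at noon, the last within 62 % to 98 %. Its noon value stands lower than the clock's, on the ground that slow loss to J, “or catalyst death, could lower this”.

Dawn ends with Z in the lead at 67.9 %, spring with Q at 70.7 %, and noon with Q at 98.1 %, the last being 10 points above the forecast.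

    Z + D ⇌ J (K = 8.61 L mol⁻¹, k = 35.5 L mol⁻¹ min⁻¹)
    J → D + Q (k = 3.78 min⁻¹)
    E + D ⇌ G (K = 12.0 L mol⁻¹, k = 28.7 L mol⁻¹ min⁻¹)
    G → D + L (k = 12.2 min⁻¹)
    J → X (k = 0.00801 min⁻¹)

In noon, X holds 41.6 % of the catalyst charged at 450 min, with Z down to 1.67 %. That Z gives noon its own clock of 0.00909 min⁻¹, faster than the 0.00772 min⁻¹ carried over. For a neighbour of noon charged with Z at 0.12 M, the time held, the clock scaled by s gives 0.00637 min⁻¹ and so Z at 5.69 %; that neighbour holds Z at 6.96 %.

The runs were computed with constants of no real substance; scatter was added.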